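## Analysis of the target

The target 28 is a 20-membered cyclophane of four benzene rings joined in the order A–O–B–CH2CH2–C–O–D–CH2CH2–A. Ring A is the hydroxy ring whose ether oxygen is para to its CH2, ring B the meta-phenylene, ring C the para-phenylene, and ring D the hydroxy ring whose OH is para to its CH2. There is no stereocentre and no alkene, so the problem is connectivity and ring closure only. The two free phenols each sit ortho to a diaryl ether oxygen and are electron-rich and oxidisable, so they are carried as methyl ethers until the last step. The hard part is closing the large ring and, above all, making the A–O–B ether. Ring B has no electron-withdrawing group, and the oxygen-bearing carbon of ring A is para to an alkyl group and ortho to an oxygen, so neither ring can act as an SNAr electrophile.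

The strategy rests on the substitution pattern of ring B. Its oxygen-bearing carbon and its CH2-bearing carbon are 1,3 across a free C–H, and the carbon meta to both is also C–H. This is what remains when an oxygen nucleophile adds to the remote carbon of a 3-triflyloxybenzyne made from a 2-silyl-5-alkylresorcinol bis(triflate). The ether carbon is a former C–OTf carbon, the C–H para to the chain is the former C–Si carbon, and the surviving C–OTf is later reduced to C–H. Because that resorcinol is symmetric about the silicon–chain axis, either triflate may leave and only one aryne can form.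

## Retrosynthetic reasoning

Target 28 is traced to its dimethyl ether 26 by cutting the two O–CH3 bonds. Methyl ethers are the smallest phenol protection, survive every earlier step, and fall to a Lewis-acid demethylation that leaves diaryl ethers intact.

Compound 26 is traced to the macrocyclic aryl triflate 25 by replacing one ring B C–H with C–OTf. The triflate is the trace of the element that controls the ring closure. A palladium-catalysed transfer hydrogenolysis with formate deletes it in one step.

Compound 25 is cut at the ring B carbon–oxygen bond of the A–O–B ether, which leads to the open-chain phenol 23 through the aryne 24. This bond is chosen because it is the one that no classical method makes easily on an unactivated meta-phenylene, and because forming it also closes the 20-membered ring. The forward reaction must meet four requirements: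
- A fluoride salt must release the aryne slowly at high dilution.
- The ring A phenoxide must attack the aryne carbon remote from the remaining triflate.
- The aryl anion next to the C–OTf carbon must be protonated before it can expel that triflate. For this reason the phenol is used un-ionised and a hindered alcohol is present as a proton reservoir.
- Ring closure must outrun intermolecular capture.

Phenol 23 is traced to the stilbene bis(triflate) 21 by re-forming the A–D double bond and the benzyl ether on ring A. One hydrogenation then saturates the bridge and frees the only phenol in the molecule, after the triflates are already in place. Compound 21 comes from the 2-silylresorcinol 20 by O-sulfonylation, and 20 from the bis(methoxymethyl) ether 18. The acetals are removed by a buffered silyl triflate method that passes through the silyl ether 19, so the electron-rich aryl–silicon bond never meets a protic acid.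

Stilbene 18 is cut at the A–D double bond into aldehyde 13 and the phosphonium salt 16. A Wittig reaction is the dependable way to make a bibenzyl bridge, and its geometry is of no consequence. Salt 16 comes in two steps from the commercial benzyl-protected aldehyde 14 through alcohol 15.

Aldehyde 13 is cut at the ring D carbon–oxygen bond of the C–O–D ether into phenol 11 and the aryl bromide 12. A copper-catalysed coupling is preferred to an SNAr reaction here. SNAr would require a carbonyl para to the leaving group on ring C, which would force the ether to be made before the B–C bridge and would leave the silicon to be introduced in the presence of carbonyl groups. The ring C phenol of 11, by contrast, is already at hand.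

Phenol 11 is cut at the carbon–silicon bond, leading to 8. The carbon between the two acetal oxygens is by far the most acidic ring position, and 8 carries no other group that an alkyllithium would attack, so the silicon is placed on this small fragment.

Phenol 8 is traced through stilbene 6 to aldehyde 2 and phosphonium salt 4 (Wittig disconnection of the B–C bridge). The hydrogenation that saturates 6 also removes the benzyl group from ring C. Aldehyde 2 is the bis-acetal of the symmetric dihydroxy aldehyde 1, and salt 4 comes from the benzylic chloride 3.

## Alternatives that were turned down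

Alternative 1: The C–O–D ether is cut at the oxygen–ring D bond. In the forward direction the open-chain diphenol A2 carries a 2,6-dibromophenol on ring D and a 2,6-dichlorophenol on ring C. A thallium-based two-electron oxidant in methanol oxidises the dibromophenol, the dichlorophenol oxygen attacks a bromine-bearing ortho carbon, and a metal reductant expels bromide to give the trihalogenated macrocycle A1.
- In its favour: the closure uses the hydroxyl that ring D has anyway, and oxidative closures of this kind are established for diaryl ether macrocycles. On precedent it is stronger than the chosen route.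
- Against it: four halogens must be installed and three (two chlorines, one bromine) must be removed from A1. The aryl halides rule out Pd/C hydrogenation for the bibenzyl bridges. The oxidant is toxic and stoichiometric and must spare the electron-rich ring A. The A–O–B ether to the unactivated ring B is not addressed and needs its own coupling.
- Comparison: the chosen route uses one removable triflate instead of four halogens, closes the ring without a metal, and solves the hardest ether in the same step.

Alternative 2: One carbon of the A–D bridge is removed, giving the 19-membered diaryl ketone A4. A silyl diazoalkane with a Lewis acid would add to the carbonyl, an aryl group would migrate with loss of nitrogen, and desilylation would give the 20-membered ketone A3.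
- In its favour: either migration leads to the same CH2CH2 bridge after deoxygenation, so migratory aptitude is no concern, and ketone homologation is a known reaction type.
- Against it: the step does not close the macrocycle, so A4 needs its own, more strained, ring closure. A diaryl ketone flanked by para-oxygenated rings is a weak electrophile for a diazoalkane. The product A3 is an aryl benzyl ketone and more reactive than A4, so repeated insertion competes. The carbonyl must then be removed in further steps.
- Comparison: it is behind the chosen route on step economy and on what the key step achieves, and has no point on which it is clearly stronger.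

Alternative 3: The A–O–B ether is cut at the oxygen–ring A bond. The open-chain fluoronitroarene A6 carries a phenol on ring B. Carbonate base in a dipolar aprotic solvent at high dilution displaces the fluoride ortho to the nitro group and gives the nitro macrocycle A5.
- In its favour: this is the most reliable closure of the four, since SNAr macrocyclisation of ortho-nitro fluoroarenes is well established. The nitro group also sits exactly where the ring A hydroxyl is needed, and ring B needs only one oxygen. On reliability it is stronger than the chosen route.
- Against it: turning NO2 into OH takes reduction, diazotisation and hydrolysis. The diazonium ion would sit on a macrocycle full of electron-rich arenes, which invites azo coupling and reduction. The nitro group also forbids catalytic hydrogenation of the bridges once it is present.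
- Comparison: the chosen strategy forms the same ether with reversed polarity and corrects its auxiliary group in one mild step instead of three. The price is a ring closure without direct precedent.

Key step: step 13

Assumption: stilbenes 6, 18, 20 and 21 are expected as E/Z mixtures and are written without alkene descriptors, since both double bonds are hydrogenated later.

## Route

Step 1
Reactants: 1 3,5-dihydroxybenzaldehyde
Product: 2 3,5-bis(methoxymethoxy)benzaldehyde
Conditions: MOMCl (2.5 equiv), iPr2NEt (3 equiv), CH2Cl2, 0 °C → rt
Reagents that add atoms: chloromethyl methyl ether, COCCl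
Why: O-alkylation of both phenols by the reactive chloromethyl ether; the acetals withstand base and hydrogenation and later direct lithiation to the carbon between them.

Step 2
Reactants: 3 4-(benzyloxy)benzyl chloride
Product: 4 [4-(benzyloxy)benzyl]triphenylphosphonium chloride
Conditions: PPh3, toluene, reflux
Reagents that add atoms: triphenylphosphine, c1ccc(cc1)P(c1ccccc1)c1ccccc1
Why: SN2 quaternisation of a benzylic chloride; the salt should precipitate from toluene.

Step 3
Reactants: 4 [4-(benzyloxy)benzyl]triphenylphosphonium chloride; 2 3,5-bis(methoxymethoxy)benzaldehyde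
Product: 6 1-(benzyloxy)-4-{2-[3,5-bis(methoxymethoxy)phenyl]ethenyl}benzene (E/Z mixture), via phosphorus ylide 5 (not isolated)
Conditions: KOtBu, THF, 0 °C; then 2, 0 °C → rt
Reagents that add atoms: none
Why: Wittig olefination of a non-enolisable aryl aldehyde with a semi-stabilised benzylic ylide; it joins rings B and C, and the alkene geometry does not matter.

Step 4
Reactants: 6 1-(benzyloxy)-4-{2-[3,5-bis(methoxymethoxy)phenyl]ethenyl}benzene
Product: 8 4-{2-[3,5-bis(methoxymethoxy)phenyl]ethyl}phenol, via benzyl ether bibenzyl 7 (not isolated)
Conditions: H2 (1 atm), 10% Pd/C, EtOAc/EtOH, rt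
Reagents that add atoms: none
Why: Heterogeneous hydrogenation saturates the stilbene and then hydrogenolyses the benzylic C–O bond; the acetals are inert under neutral conditions, so only the ring C phenol is freed.

Step 5
Reactants: 8 4-{2-[3,5-bis(methoxymethoxy)phenyl]ethyl}phenol
Product: 11 4-{2-[3,5-bis(methoxymethoxy)-4-(trimethylsilyl)phenyl]ethyl}phenol, via dilithio species 9 (not isolated), via bis(trimethylsilyl) compound 10 (not isolated)
Conditions: n-BuLi (2.3 equiv), THF, 0 °C; TMSCl (3 equiv), 0 °C → rt; then K2CO3, MeOH, rt
Reagents that add atoms: chlorotrimethylsilane, C[Si](C)(C)Cl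
Why: Directed ortho-metalation: after deprotonation of the phenol, the second equivalent lithiates the carbon flanked by both acetal oxygens, the doubly chelated and most acidic ring site. Silylation at carbon and oxygen is followed by methanolysis of the O–Si bond only.

Step 6
Reactants: 11 4-{2-[3,5-bis(methoxymethoxy)-4-(trimethylsilyl)phenyl]ethyl}phenol; 12 3-bromo-4-methoxybenzaldehyde
Product: 13 3-(4-{2-[3,5-bis(methoxymethoxy)-4-(trimethylsilyl)phenyl]ethyl}phenoxy)-4-methoxybenzaldehyde
Conditions: CuI (10 mol %), N,N-dimethylglycine hydrochloride (30 mol %), Cs2CO3, 1,4-dioxane, 90 °C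
Reagents that add atoms: none
Why: Ligand-accelerated Ullmann diaryl ether synthesis between an unhindered para-alkylphenol and an aryl bromide; the non-enolisable aldehyde, the acetals and the aryl–silicon bond tolerate carbonate base.

Step 7
Reactants: 14 4-(benzyloxy)-3-methoxybenzaldehyde
Product: 15 [4-(benzyloxy)-3-methoxyphenyl]methanol
Conditions: NaBH4, MeOH, 0 °C
Reagents that add atoms: none
Why: Hydride reduction of an aryl aldehyde to the benzylic alcohol.

Step 8
Reactants: 15 [4-(benzyloxy)-3-methoxyphenyl]methanol
Product: 16 [4-(benzyloxy)-3-methoxybenzyl]triphenylphosphonium bromide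
Conditions: PPh3·HBr, MeCN, reflux
Reagents that add atoms: triphenylphosphine hydrobromide, [Br-].c1ccc(cc1)[PH+](c1ccccc1)c1ccccc1
Why: The electron-rich benzylic alcohol is activated by the acidic salt and captured by the phosphine, giving the phosphonium salt directly with loss of water; the aryl benzyl ether is stable to the buffered acid.

Step 9
Reactants: 16 [4-(benzyloxy)-3-methoxybenzyl]triphenylphosphonium bromide; 13 3-(4-{2-[3,5-bis(methoxymethoxy)-4-(trimethylsilyl)phenyl]ethyl}phenoxy)-4-methoxybenzaldehyde
Product: 18 1-(benzyloxy)-2-methoxy-4-{2-[3-(4-{2-[3,5-bis(methoxymethoxy)-4-(trimethylsilyl)phenyl]ethyl}phenoxy)-4-methoxyphenyl]ethenyl}benzene (E/Z mixture), via phosphorus ylide 17 (not isolated)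
Conditions: KOtBu, THF, 0 °C; then 13, 0 °C → rt
Reagents that add atoms: none
Why: Second Wittig olefination, joining rings A and D; the benzyl ether on ring A enters only now, after the organolithium step.

Step 10
Reactants: 18 stilbene bis(methoxymethyl) ether
Product: 20 5-{2-[4-(5-{2-[4-(benzyloxy)-3-methoxyphenyl]ethenyl}-2-methoxyphenoxy)phenyl]ethyl}-2-(trimethylsilyl)benzene-1,3-diol (E/Z mixture), via bis(trimethylsilyl ether) 19 (not isolated)
Conditions: TMSOTf (4 equiv), 2,2'-bipyridyl (6 equiv), MeCN, 0 °C → rt; then H2O, rt
Reagents that add atoms: none
Why: Buffered silyl triflate cleavage of aryl methoxymethyl ethers: the acetal carbon is transferred to the bipyridyl and the aryl oxygens are silylated, and water then hydrolyses the O–Si bonds. No strong protic acid is present, which should prevent ipso-protonation of the electron-rich aryl–silicon bond; methyl and benzyl ethers are untouched. The diol is used crude.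

Step 11
Reactants: 20 2-silylresorcinol stilbene
Product: 21 5-{2-[4-(5-{2-[4-(benzyloxy)-3-methoxyphenyl]ethenyl}-2-methoxyphenoxy)phenyl]ethyl}-2-(trimethylsilyl)-1,3-phenylene bis(trifluoromethanesulfonate) (E/Z mixture)
Conditions: Tf2O (2.4 equiv), pyridine, CH2Cl2, −20 → 0 °C
Reagents that add atoms: trifluoromethanesulfonic anhydride, O=S(=O)(OS(=O)(=O)C(F)(F)F)C(F)(F)F
Why: O-sulfonylation of both phenols, the standard way to ortho-silylaryl triflates; the ring then becomes electron-poor and the aryl–silicon bond is no longer acid-sensitive.

Step 12
Reactants: 21 stilbene bis(triflate)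
Product: 23 5-{2-[4-(5-{2-[4-hydroxy-3-methoxyphenyl]ethyl}-2-methoxyphenoxy)phenyl]ethyl}-2-(trimethylsilyl)-1,3-phenylene bis(trifluoromethanesulfonate), via benzyl ether bibenzyl 22 (not isolated)
Conditions: H2 (1 atm), 10% Pd/C, EtOAc, rt
Reagents that add atoms: none
Why: Alkene hydrogenation followed by hydrogenolysis of the benzyl ether; aryl triflates are not reduced over Pd/C without added base and the aryl–silicon bond is inert, so the ring A phenol appears as the only free OH.

Step 13
Reactants: 23 silyl bis(triflate) phenol
Product: 25 macrocyclic aryl triflate (20-membered ring A–O–B–CH2CH2–C–O–D–CH2CH2–, OMe on ring A ortho to the A–O–B oxygen, OMe on ring D para to its CH2, OTf on ring B meta to both O and CH2), via aryne 24 (not isolated)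
Conditions: CsF (4 equiv), t-BuOH (5% v/v), MeCN, 40 °C, 23 added by syringe pump over 12 h to 1 mM
Reagents that add atoms: none
Why: Proposed new method: fluoride attacks silicon and the silicate expels one of the two equivalent triflates, so a single 3-triflyloxy-5-alkylbenzyne 24 forms; the ring A phenol, as its fluoride-bound phenoxide, adds to the aryne carbon not adjacent to the triflate, and the aryl anion that appears next to the C–OTf carbon is protonated by tert-butanol or HF to give 25. The closest known reactions are the intermolecular fluoride-induced O-arylation of phenols with ortho-silylaryl triflates and the remote-selective addition of nucleophiles to 3-triflyloxybenzynes; neither has been used to close a macrocycle. The 20-membered ring closes by attack of the tethered oxygen on one carbon of the strained triple bond, with the second aryne carbon ending outside the ring; attack at the other carbon would give a 21-membered para isomer. The regiochemistry is secured by the triflyloxy group, whose inductive pull distorts the aryne so that the remote carbon is the more electrophilic one and places the developing negative charge next to the C–O dipole; the remote carbon is also flanked only by a C–H. Cyclisation over oligomerisation rests on pseudo-high dilution, on the slow release of fluoride from sparingly soluble CsF, and on the fact that each aryne is born tethered to its own phenoxide. The point that needs a deliberate measure is the adduct anion, which if left unprotonated can expel the second triflate and start a second aryne; therefore no carbonate base is used, the phenol enters un-ionised, and tert-butanol, which adds only sluggishly to arynes under fluoride conditions, is present in large excess as proton reservoir. No stereocentre is formed.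

Step 14
Reactants: 25 macrocyclic aryl triflate
Product: 26 macrocyclic dimethyl ether (ring B now unsubstituted apart from O and CH2)
Conditions: Pd(OAc)2 (10 mol %), dppf (12 mol %), HCO2H, Et3N, DMF, 70 °C
Reagents that add atoms: none
Why: Palladium-catalysed transfer hydrogenolysis of an aryl triflate: oxidative addition, exchange of triflate for formate, loss of CO2 and C–H reductive elimination; diaryl and methyl ethers are inert.

Step 15
Reactants: 26 macrocyclic dimethyl ether
Product: 28 target CNP0329842.0, via bis(dibromoboryl) ether 27 (not isolated)
Conditions: BBr3 (6 equiv), CH2Cl2, −78 °C → rt; then H2O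
Reagents that add atoms: none
Why: Lewis-acid demethylation: boron coordinates each methoxy oxygen and bromide attacks the methyl group; diaryl ethers lack an sp3 carbon for this attack and survive, and aqueous work-up hydrolyses the aryl borates to the two phenols.

## Compound list

1 | 3,5-dihydroxybenzaldehyde | O=Cc1cc(O)cc(O)c1 | starting material
2 | 3,5-bis(methoxymethoxy)benzaldehyde | COCOc1cc(C=O)cc(OCOC)c1 | intermediate
3 | 4-(benzyloxy)benzyl chloride | ClCc1ccc(OCc2ccccc2)cc1 | starting material
4 | [4-(benzyloxy)benzyl]triphenylphosphonium chloride | [Cl-].c1ccc(cc1)[P+](Cc1ccc(OCc2ccccc2)cc1)(c1ccccc1)c1ccccc1 | intermediate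
5 | [4-(benzyloxy)benzylidene]triphenylphosphorane (ylide, formed in the flask) | c1ccc(cc1)[P+]([CH-]c1ccc(OCc2ccccc2)cc1)(c1ccccc1)c1ccccc1 | intermediate
6 | 1-(benzyloxy)-4-{2-[3,5-bis(methoxymethoxy)phenyl]ethenyl}benzene (E/Z mixture) | COCOc1cc(C=Cc2ccc(OCc3ccccc3)cc2)cc(OCOC)c1 | intermediate
7 | 1-(benzyloxy)-4-{2-[3,5-bis(methoxymethoxy)phenyl]ethyl}benzene (formed in the flask) | COCOc1cc(CCc2ccc(OCc3ccccc3)cc2)cc(OCOC)c1 | intermediate
8 | 4-{2-[3,5-bis(methoxymethoxy)phenyl]ethyl}phenol | COCOc1cc(CCc2ccc(O)cc2)cc(OCOC)c1 | intermediate
9 | lithium 4-{2-[4-lithio-3,5-bis(methoxymethoxy)phenyl]ethyl}phenoxide (formed in the flask) | [Li]Oc1ccc(CCc2cc(OCOC)c([Li])c(OCOC)c2)cc1 | intermediate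
10 | {4-[2-(4-trimethylsilyloxyphenyl)ethyl]-2,6-bis(methoxymethoxy)phenyl}trimethylsilane (formed in the flask) | COCOc1cc(CCc2ccc(O[Si](C)(C)C)cc2)cc(OCOC)c1[Si](C)(C)C | intermediate
11 | 4-{2-[3,5-bis(methoxymethoxy)-4-(trimethylsilyl)phenyl]ethyl}phenol | COCOc1cc(CCc2ccc(O)cc2)cc(OCOC)c1[Si](C)(C)C | intermediate
12 | 3-bromo-4-methoxybenzaldehyde | COc1ccc(C=O)cc1Br | starting material
13 | 3-(4-{2-[3,5-bis(methoxymethoxy)-4-(trimethylsilyl)phenyl]ethyl}phenoxy)-4-methoxybenzaldehyde | COCOc1cc(CCc2ccc(Oc3cc(C=O)ccc3OC)cc2)cc(OCOC)c1[Si](C)(C)C | intermediate
14 | 4-(benzyloxy)-3-methoxybenzaldehyde | COc1cc(C=O)ccc1OCc1ccccc1 | starting material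
15 | [4-(benzyloxy)-3-methoxyphenyl]methanol | COc1cc(CO)ccc1OCc1ccccc1 | intermediate
16 | [4-(benzyloxy)-3-methoxybenzyl]triphenylphosphonium bromide | [Br-].COc1cc(C[P+](c2ccccc2)(c2ccccc2)c2ccccc2)ccc1OCc1ccccc1 | intermediate
17 | [4-(benzyloxy)-3-methoxybenzylidene]triphenylphosphorane (ylide, formed in the flask) | COc1cc([CH-][P+](c2ccccc2)(c2ccccc2)c2ccccc2)ccc1OCc1ccccc1 | intermediate
18 | 1-(benzyloxy)-2-methoxy-4-{2-[3-(4-{2-[3,5-bis(methoxymethoxy)-4-(trimethylsilyl)phenyl]ethyl}phenoxy)-4-methoxyphenyl]ethenyl}benzene (E/Z mixture) | COCOc1cc(CCc2ccc(Oc3cc(C=Cc4ccc(OCc5ccccc5)c(OC)c4)ccc3OC)cc2)cc(OCOC)c1[Si](C)(C)C | intermediate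
19 | bis(trimethylsilyl ether) of 20 (formed in the flask) | C[Si](C)(C)Oc1cc(CCc2ccc(Oc3cc(C=Cc4ccc(OCc5ccccc5)c(OC)c4)ccc3OC)cc2)cc(O[Si](C)(C)C)c1[Si](C)(C)C | intermediate
20 | 5-{2-[4-(5-{2-[4-(benzyloxy)-3-methoxyphenyl]ethenyl}-2-methoxyphenoxy)phenyl]ethyl}-2-(trimethylsilyl)benzene-1,3-diol (E/Z mixture) | Oc1cc(CCc2ccc(Oc3cc(C=Cc4ccc(OCc5ccccc5)c(OC)c4)ccc3OC)cc2)cc(O)c1[Si](C)(C)C | intermediate
21 | 5-{2-[4-(5-{2-[4-(benzyloxy)-3-methoxyphenyl]ethenyl}-2-methoxyphenoxy)phenyl]ethyl}-2-(trimethylsilyl)-1,3-phenylene bis(trifluoromethanesulfonate) (E/Z mixture) | FC(F)(F)S(=O)(=O)Oc1cc(CCc2ccc(Oc3cc(C=Cc4ccc(OCc5ccccc5)c(OC)c4)ccc3OC)cc2)cc(OS(=O)(=O)C(F)(F)F)c1[Si](C)(C)C | intermediate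
22 | 5-{2-[4-(5-{2-[4-(benzyloxy)-3-methoxyphenyl]ethyl}-2-methoxyphenoxy)phenyl]ethyl}-2-(trimethylsilyl)-1,3-phenylene bis(trifluoromethanesulfonate) (formed in the flask) | FC(F)(F)S(=O)(=O)Oc1cc(CCc2ccc(Oc3cc(CCc4ccc(OCc5ccccc5)c(OC)c4)ccc3OC)cc2)cc(OS(=O)(=O)C(F)(F)F)c1[Si](C)(C)C | intermediate
23 | 5-{2-[4-(5-{2-[4-hydroxy-3-methoxyphenyl]ethyl}-2-methoxyphenoxy)phenyl]ethyl}-2-(trimethylsilyl)-1,3-phenylene bis(trifluoromethanesulfonate) | COc1cc(CCc2ccc(OC)c(Oc3ccc(CCc4cc(OS(=O)(=O)C(F)(F)F)c([Si](C)(C)C)c(OS(=O)(=O)C(F)(F)F)c4)cc3)c2)ccc1O | intermediate
24 | 3-triflyloxy-5-alkylbenzyne derived from 23 by loss of the silyl group and one triflate (formed in the flask) | COc1cc(CCc2ccc(OC)c(Oc3ccc(CCC4=CC#CC(OS(=O)(=O)C(F)(F)F)=C4)cc3)c2)ccc1O | intermediate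
25 | macrocyclic aryl triflate: 20-membered ring, OMe on rings A and D, OTf on ring B meta to both its O and its CH2 | COc1cc2ccc1Oc1cc(OS(=O)(=O)C(F)(F)F)cc(c1)CCc1ccc(cc1)Oc1cc(ccc1OC)CC2 | intermediate
26 | macrocyclic dimethyl ether of 28 | COc1cc2ccc1Oc1cccc(c1)CCc1ccc(cc1)Oc1cc(ccc1OC)CC2 | intermediate
27 | bis(dibromoboryl) ether of 28 (formed in the flask) | BrB(Br)Oc1cc2ccc1Oc1cccc(c1)CCc1ccc(cc1)Oc1cc(ccc1OB(Br)Br)CC2 | intermediate
28 | CNP0329842.0: 20-membered macrocycle A–O–B–CH2CH2–C–O–D–CH2CH2– with OH on ring A (ortho to its ether O, meta to its CH2) and OH on ring D (ortho to its ether O, para to its CH2) | Oc1cc2ccc1Oc1cccc(c1)CCc1ccc(cc1)Oc1cc(ccc1O)CC2 | target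

## Step count and least certain steps

Total: 15 steps. Longest linear sequence: 12 steps (steps 1, 3, 4, 5, 6, 9, 10, 11, 12, 13, 14, 15, from 1).

Step 13 (key step). Three processes can divert the aryne or its adduct:
- loss of the second triflate from the adduct anion before it is protonated, which starts a second aryne and leads to decomposition;
- intermolecular capture of the aryne by a phenoxide of another molecule, giving oligomers;
- interception of the aryne by fluoride or by the alcohol, because a 20-membered closure has a low effective molarity.

Fallback, using known reaction types and reversed polarity: the ring B resorcinol becomes the nucleophile and ring A an aryl bromide. The fallback sets out from 8 and returns at 25.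
- Copper-catalysed coupling of 8 with 12, as in step 6, should give the unsilylated diaryl ether aldehyde F1.
- Commercial (4-bromo-3-methoxyphenyl)methanol and PPh3·HBr should give (4-bromo-3-methoxybenzyl)triphenylphosphonium bromide F2.
- Wittig reaction of F1 with the ylide of F2 (KOtBu, THF) should give the bromostilbene F3.
- Diimide reduction (TsNHNH2, NaOAc, aqueous DME, reflux) should saturate the alkene without touching the bromide and give the bibenzyl F4.
- HCl in MeOH should remove both acetals, which is unproblematic without silicon, and give the bromo resorcinol F5.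
- Intramolecular Ullmann etherification at high dilution (CuI, N,N-dimethylglycine, Cs2CO3, dioxane, 100 °C) should give the macrocyclic phenol F6. Either resorcinol oxygen is equivalent.
- Tf2O and pyridine should convert F6 into 25.

Step 10. The risk is ipso-protonation and loss of the trimethylsilyl group, during the aqueous stage of the acetal cleavage or on handling the electron-rich diol. Fallback: the acetals are replaced by diethylcarbamates, which direct the lithiation equally well and are removed by hydride, not acid. It sets out from 1 and returns at 20.
- Diethylcarbamoyl chloride and K2CO3 should convert 1 into the bis(carbamate) aldehyde F7.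
- Wittig reaction with ylide 5 should give the stilbene F8.
- H2 over Pd/C should give the phenol F9.
- s-BuLi/TMEDA at −78 °C followed by TMSCl and methanolysis of the O-silyl group should give the silylated phenol F10.
- Copper-catalysed coupling with 12 should give the aldehyde F11.
- Wittig reaction with ylide 17 should give the stilbene F12.
- LiAlH4 in THF should cleave both carbamates and, after neutral work-up, give 20.

Step 12. The risk is hydrogenolysis of the aryl C–O bonds of the triflates on the palladium surface, or stalling of the debenzylation after the alkene is saturated. Fallback, from 21 to 23 without a metal hydride surface: diimide (TsNHNH2, NaOAc, aqueous DME, reflux) reduces only the alkene and gives 22, which is isolated. BCl3 with pentamethylbenzene in CH2Cl2 at −78 °C then removes the benzyl group as a cation and gives 23. This fallback makes no compound outside the list (F0).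

Step 6. The risk is slow oxidative addition at the bromide flanked by a methoxy group, so that the coupling stalls while the aldehyde degrades under hot carbonate. Fallback, from 11 to 13: oxidative Chan–Lam coupling of 11 with commercial (5-formyl-2-methoxyphenyl)boronic acid (Cu(OAc)2, pyridine, 4 Å molecular sieves, CH2Cl2, air, rt) forms the same ether at room temperature. This fallback makes no compound outside the list (F0).

## Further compounds

F1 | step 13 | 3-(4-{2-[3,5-bis(methoxymethoxy)phenyl]ethyl}phenoxy)-4-methoxybenzaldehyde | COCOc1cc(CCc2ccc(Oc3cc(C=O)ccc3OC)cc2)cc(OCOC)c1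
F2 | step 13 | (4-bromo-3-methoxybenzyl)triphenylphosphonium bromide | [Br-].COc1cc(C[P+](c2ccccc2)(c2ccccc2)c2ccccc2)ccc1Br
F3 | step 13 | 1-bromo-2-methoxy-4-{2-[3-(4-{2-[3,5-bis(methoxymethoxy)phenyl]ethyl}phenoxy)-4-methoxyphenyl]ethenyl}benzene (E/Z mixture) | COCOc1cc(CCc2ccc(Oc3cc(C=Cc4ccc(Br)c(OC)c4)ccc3OC)cc2)cc(OCOC)c1
F4 | step 13 | 1-bromo-2-methoxy-4-{2-[3-(4-{2-[3,5-bis(methoxymethoxy)phenyl]ethyl}phenoxy)-4-methoxyphenyl]ethyl}benzene | COCOc1cc(CCc2ccc(Oc3cc(CCc4ccc(Br)c(OC)c4)ccc3OC)cc2)cc(OCOC)c1
F5 | step 13 | 5-{2-[4-(5-{2-[4-bromo-3-methoxyphenyl]ethyl}-2-methoxyphenoxy)phenyl]ethyl}benzene-1,3-diol | Oc1cc(CCc2ccc(Oc3cc(CCc4ccc(Br)c(OC)c4)ccc3OC)cc2)cc(O)c1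
F6 | step 13 | macrocyclic phenol: 25 with OH in place of OTf on ring B | COc1cc2ccc1Oc1cc(O)cc(c1)CCc1ccc(cc1)Oc1cc(ccc1OC)CC2
F7 | step 10 | 5-formyl-1,3-phenylene bis(diethylcarbamate) | CCN(CC)C(=O)Oc1cc(C=O)cc(OC(=O)N(CC)CC)c1
F8 | step 10 | 5-{2-[4-(benzyloxy)phenyl]ethenyl}-1,3-phenylene bis(diethylcarbamate) (E/Z mixture) | CCN(CC)C(=O)Oc1cc(C=Cc2ccc(OCc3ccccc3)cc2)cc(OC(=O)N(CC)CC)c1
F9 | step 10 | 5-[2-(4-hydroxyphenyl)ethyl]-1,3-phenylene bis(diethylcarbamate) | CCN(CC)C(=O)Oc1cc(CCc2ccc(O)cc2)cc(OC(=O)N(CC)CC)c1
F10 | step 10 | 5-[2-(4-hydroxyphenyl)ethyl]-2-(trimethylsilyl)-1,3-phenylene bis(diethylcarbamate) | CCN(CC)C(=O)Oc1cc(CCc2ccc(O)cc2)cc(OC(=O)N(CC)CC)c1[Si](C)(C)C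
F11 | step 10 | 5-{2-[4-(5-formyl-2-methoxyphenoxy)phenyl]ethyl}-2-(trimethylsilyl)-1,3-phenylene bis(diethylcarbamate) | CCN(CC)C(=O)Oc1cc(CCc2ccc(Oc3cc(C=O)ccc3OC)cc2)cc(OC(=O)N(CC)CC)c1[Si](C)(C)C
F12 | step 10 | 5-{2-[4-(5-{2-[4-(benzyloxy)-3-methoxyphenyl]ethenyl}-2-methoxyphenoxy)phenyl]ethyl}-2-(trimethylsilyl)-1,3-phenylene bis(diethylcarbamate) (E/Z mixture) | CCN(CC)C(=O)Oc1cc(CCc2ccc(Oc3cc(C=Cc4ccc(OCc5ccccc5)c(OC)c4)ccc3OC)cc2)cc(OC(=O)N(CC)CC)c1[Si](C)(C)C
F0 | step 12 | none | none
F0 | step 6 | none | none
A1 | alternative 1 | trihalogenated macrocycle, ring A methyl ether | COc1cc2ccc1Oc1cccc(c1)CCc1cc(Cl)c(c(Cl)c1)Oc1cc(cc(Br)c1O)CC2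
A2 | alternative 1 | open-chain diphenol with 3,5-dibromo-4-hydroxyphenyl ring D and 3,5-dichloro-4-hydroxyphenyl ring C | COc1cc(CCc2cc(Br)c(O)c(Br)c2)ccc1Oc1cccc(CCc2cc(Cl)c(O)c(Cl)c2)c1
A3 | alternative 2 | 20-membered homologated ketone (ring D migration shown) | COc1cc2ccc1Oc1cccc(c1)CCc1ccc(cc1)Oc1cc(ccc1OC)CC2=O
A4 | alternative 2 | 19-membered macrocyclic diaryl ketone A–CO–D | COc1cc2ccc1Oc1cccc(c1)CCc1ccc(cc1)Oc1cc(ccc1OC)C2=O
A5 | alternative 3 | nitro macrocycle, ring D methyl ether | [O-][N+](=O)c1cc2ccc1Oc1cccc(c1)CCc1ccc(cc1)Oc1cc(ccc1OC)CC2
A6 | alternative 3 | open-chain 4-fluoro-3-nitrophenyl precursor with ring B phenol | [O-][N+](=O)c1cc(CCc2ccc(OC)c(Oc3ccc(CCc4cccc(O)c4)cc3)c2)ccc1F
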